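**Plan**

1. Retrosynthesis first removes C3–Br (electrophilic substitution of the free indole), then the N-sulfonyl group and the C2=C3 double bond, and trades C5–Br and C7–Br for C–Si bonds.
2. The benzene ring is then cut at C3a–C7a, C4–C5 and C6–C7 into an N-tosyl ynamide-tethered 1,6-diyne (N1, C2, C3, C3a, C4, C7a, C7) and methoxy(trimethylsilyl)acetylene (C5, C6).
3. Enabling feature: C5 and C7 lie 1,3 across the methoxy-bearing C6, so C7 maps onto the silylated ynamide terminus and C6/C5 onto the O- and Si-bearing carbons of the ynol ether; silicon marks both future bromine positions on the benzene ring.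
4. The diyne is cut at the N–C(sp) bond into N-(but-3-ynyl)tosylamide and an alkynyl(phenyl)iodonium salt; the ynol ether comes from chloroacetaldehyde dimethyl acetal.
5. Forward: the benzene ring and the five-membered nitrogen ring close together in one rhodium-catalysed [2+2+2] cycloaddition, followed by double ipso-bromodesilylation, dehydrogenation, detosylation and C3 bromination.
6. The target has no stereocentre, so no stereocontrol is needed.

Key step: step 5

Remark: indole numbering (N1, C2, C3, C3a, C4–C7, C7a) is used for all bicyclic compounds, and the target is taken as the achiral 1H-indole tautomer.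

**Route**

Step 1
Reactants: 1 but-3-yn-1-amine; 2 p-toluenesulfonyl chloride
Product: 3 N-(but-3-yn-1-yl)-4-methylbenzenesulfonamide
Conditions: Et3N, CH2Cl2, 0 °C to rt
Reagents that add atoms: none
Why: N-sulfonylation of a primary amine with a sulfonyl chloride is routine, and the terminal alkyne is inert to these conditions.

Step 2
Reactants: 4 bis(trimethylsilyl)acetylene; 5 (diacetoxyiodo)benzene
Product: 7 phenyl[(trimethylsilyl)ethynyl]iodonium trifluoromethanesulfonate, via oxo-bridged bis(phenyliodine triflate) 6 (not isolated)
Conditions: Tf2O (0.5 equiv), CH2Cl2, 0 °C; then 4, 0 °C to rt; precipitation with Et2O/hexane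
Reagents that add atoms: trifluoromethanesulfonic anhydride, O=S(=O)(OS(=O)(=O)C(F)(F)F)C(F)(F)F
Why: Tf2O turns PhI(OAc)2 into a highly electrophilic oxo-bridged trivalent iodine triflate, which exchanges one C–Si bond of the bis-silyl alkyne for a C–I bond (silicon-to-iodine ligand exchange), the standard entry to silylethynyl(phenyl)iodonium triflates.

Step 3
Reactants: 3 N-(but-3-yn-1-yl)-4-methylbenzenesulfonamide; 7 phenyl[(trimethylsilyl)ethynyl]iodonium trifluoromethanesulfonate
Product: 9 N-(but-3-yn-1-yl)-4-methyl-N-[(trimethylsilyl)ethynyl]benzenesulfonamide, via potassium sulfonamidate 8 (not isolated)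
Conditions: KN(SiMe3)2 (1.0 equiv), toluene, 0 °C; then 7, 0 °C to rt
Reagents that add atoms: none
Why: N-alkynylation with an alkynyliodonium salt: the sulfonamide anion adds to the silyl-bearing carbon, iodobenzene leaves to give an alkylidene carbene, and a fast 1,2-silyl shift delivers the C-silyl ynamide; no copper is present, so the free terminal alkyne (far less acidic than N–H) is not coupled.

Step 4
Reactants: 10 chloroacetaldehyde dimethyl acetal
Product: 12 methoxy(trimethylsilyl)acetylene, via lithium methoxyacetylide 11 (not isolated)
Conditions: LiNEt2 (3 equiv, from n-BuLi and Et2NH), THF, 0 °C; then Me3SiCl (2.2 equiv), −78 °C to rt; fractional distillation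
Reagents that add atoms: chlorotrimethylsilane, C[Si](C)(C)Cl
Why: Successive base-induced eliminations of methanol and HCl from the chloroacetal (the classical route to methoxyacetylene) followed by deprotonation give the alkoxyacetylide in one flask, and C-silylation of this acetylide with Me3SiCl is a standard trapping.

Step 5
Reactants: 9 N-(but-3-yn-1-yl)-4-methyl-N-[(trimethylsilyl)ethynyl]benzenesulfonamide; 12 methoxy(trimethylsilyl)acetylene
Product: 13 6-methoxy-1-tosyl-5,7-bis(trimethylsilyl)indoline
Conditions: RhCl(PPh3)3 (10 mol %), 12 (3 equiv), toluene, 60 °C, slow addition of 9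
Reagents that add atoms: none
Why: Oxidative coupling of the ynamide and the butynyl alkyne of 9 on monovalent rhodium should give a trivalent rhodacyclopentadiene in which the C3a–C7a bond, and with it the five-membered nitrogen ring, already exists (closure by metallacycle formation across the N–CH2–CH2 tether); insertion of 12 into a Rh–C bond and C–C reductive elimination then form C4–C5 and C6–C7 and close the benzene ring, the whole being a crossed [2+2+2] alkyne cyclotrimerisation. The closest known reaction type is the RhCl(PPh3)3-catalysed cocyclisation of sulfonyl-ynamide-tethered 1,6-diynes with monoalkynes to indolines, and silyl- and alkoxy-substituted alkynes are established 2π partners in metal-mediated cyclotrimerisations. No stereocentre is formed. The step needs cross- over homo-cyclisation, which the bulky silyl terminus of 9, the excess of 12 and the slow addition of 9 should secure. It also needs one orientation of 12, which avoidance of a vicinal Me3Si/Me3Si contact should secure by placing the methoxy carbon next to the silylated C7 and the silyl carbon next to the unsubstituted C4. The methyl ynol ether cannot fragment to a ketene by retro-ene loss of an alkene, so it should tolerate the reaction temperature.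

Step 6
Reactants: 13 6-methoxy-1-tosyl-5,7-bis(trimethylsilyl)indoline
Product: 14 5,7-dibromo-6-methoxy-1-tosylindoline
Conditions: NBS (2.2 equiv), MeCN, 0 °C to rt, dark
Reagents that add atoms: N-bromosuccinimide, O=C1CCC(=O)N1Br
Why: Electrophilic ipso-bromodesilylation: both silylated carbons are ortho to the methoxy group (C5 also para and C7 ortho to nitrogen), attack there gives a β-silyl-stabilised arenium ion that loses silicon, and C4–H, meta to both donors, stays untouched; a position that lost silicon to a proton would still be brominated at the same carbon by ordinary electrophilic substitution.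

Step 7
Reactants: 14 5,7-dibromo-6-methoxy-1-tosylindoline
Product: 15 5,7-dibromo-6-methoxy-1-tosyl-1H-indole
Conditions: DDQ (2.5 equiv), 1,4-dioxane, 100 °C
Reagents that add atoms: none
Why: Quinone dehydrogenation of an N-sulfonylindoline: DDQ abstracts hydride from the benzylic C3–H, whose cation is stabilised by the methoxy group para to C3a, and loss of the C2 proton gives the aromatic indole; aryl bromides, the aryl ether and the sulfonamide are inert to DDQ.

Step 8
Reactants: 15 5,7-dibromo-6-methoxy-1-tosyl-1H-indole
Product: 16 5,7-dibromo-6-methoxy-1H-indole
Conditions: Cs2CO3 (3 equiv), THF/MeOH (2:1), rt to 50 °C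
Reagents that add atoms: none
Why: Methanolysis of an N-sulfonylindole: methoxide attacks sulfur and the indolide leaves, a cleavage that the electron-poor dibromoindole nucleus should accelerate and the aryl bromides tolerate.

Step 9
Reactants: 16 5,7-dibromo-6-methoxy-1H-indole
Product: 17 3,5,7-tribromo-6-methoxy-1H-indole
Conditions: NBS (1.0 equiv), DMF, 0 °C, dark
Reagents that add atoms: N-bromosuccinimide, O=C1CCC(=O)N1Br
Why: Electrophilic aromatic substitution at C3, the most nucleophilic position of an N-unsubstituted indole, with one equivalent of NBS at low temperature to avoid C2 bromination.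

**Compound list**

1 | but-3-yn-1-amine | C#CCCN | starting material
2 | p-toluenesulfonyl chloride | Cc1ccc(cc1)S(Cl)(=O)=O | starting material
3 | N-(but-3-yn-1-yl)-4-methylbenzenesulfonamide | C#CCCNS(=O)(=O)c1ccc(C)cc1 | intermediate
4 | bis(trimethylsilyl)acetylene | C[Si](C)(C)C#C[Si](C)(C)C | starting material
5 | (diacetoxyiodo)benzene | CC(=O)OI(OC(C)=O)c1ccccc1 | starting material
6 | oxo-bridged bis[phenyl(trifluoromethanesulfonyloxy)iodine] | O=S(=O)(OI(c1ccccc1)OI(c1ccccc1)OS(=O)(=O)C(F)(F)F)C(F)(F)F | intermediate
7 | phenyl[(trimethylsilyl)ethynyl]iodonium trifluoromethanesulfonate | C[Si](C)(C)C#C[I+]c1ccccc1.[O-]S(=O)(=O)C(F)(F)F | intermediate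
8 | potassium N-(but-3-yn-1-yl)-4-methylbenzenesulfonamidate | C#CCC[N-]S(=O)(=O)c1ccc(C)cc1.[K+] | intermediate
9 | N-(but-3-yn-1-yl)-4-methyl-N-[(trimethylsilyl)ethynyl]benzenesulfonamide | C[Si](C)(C)C#CN(CCC#C)S(=O)(=O)c1ccc(C)cc1 | intermediate
10 | chloroacetaldehyde dimethyl acetal | COC(CCl)OC | starting material
11 | lithium methoxyacetylide | [Li+].[C-]#COC | intermediate
12 | methoxy(trimethylsilyl)acetylene | COC#C[Si](C)(C)C | intermediate
13 | 6-methoxy-1-tosyl-5,7-bis(trimethylsilyl)indoline | COc1c([Si](C)(C)C)cc2CCN(S(=O)(=O)c3ccc(C)cc3)c2c1[Si](C)(C)C | intermediate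
14 | 5,7-dibromo-6-methoxy-1-tosylindoline | COc1c(Br)cc2CCN(S(=O)(=O)c3ccc(C)cc3)c2c1Br | intermediate
15 | 5,7-dibromo-6-methoxy-1-tosyl-1H-indole | COc1c(Br)cc2ccn(S(=O)(=O)c3ccc(C)cc3)c2c1Br | intermediate
16 | 5,7-dibromo-6-methoxy-1H-indole | COc1c(Br)cc2cc[nH]c2c1Br | intermediate
17 | 3,5,7-tribromo-6-methoxy-1H-indole | COc1c(Br)cc2c(Br)c[nH]c2c1Br | target

**Step count and risks**

Total step count: 9. Longest linear sequence: 7 steps (steps 1, 3, 5, 6, 7, 8, 9; the branch through step 2 is equally long).

Most likely to fail, in this order:

Step 5. The hindered internal ynol ether may fail to insert into the rhodacycle, leaving the diyne to oligomerise, or it may insert in the reverse orientation. The fallback abandons the cycloaddition and installs the bromines by electrophilic substitution on a preformed indoline. It sets out from 2, which should tosylate commercial 6-methoxyindoline (COc1ccc2CCNc2c1; pyridine, CH2Cl2, 0 °C to rt) to 6-methoxy-1-tosylindoline F1. NBS (2.2 equiv, MeCN, 0 °C to rt) should then brominate C5 (para to nitrogen, ortho to methoxy) and C7 (ortho to both), and the fallback returns to the route at 14.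

Step 7. Hydride abstraction from an indoline whose nitrogen carries a sulfonyl group may be too slow, and prolonged heating with the quinone may cause decomposition. The fallback replaces hydride abstraction by radical bromination and elimination. It sets out from 14: NBS with AIBN in PhCF3 at 80 °C should brominate the benzylic C3 position to racemic 3,5,7-tribromo-6-methoxy-1-tosylindoline F2, and DBU in THF at rt should eliminate HBr, returning to the route at 15.

Step 3. Addition of the sulfonamide anion to the iodonium salt may be sluggish, or the alkylidene carbene may be diverted (C–H insertion, loss of the silyl group) before the 1,2-silyl shift. The fallback is a copper-catalysed C–N cross-coupling with a bromoalkyne. Commercial ethynyltrimethylsilane (C#C[Si](C)(C)C) should be brominated with NBS and catalytic AgNO3 in acetone at rt to (bromoethynyl)trimethylsilane F3. F3 is then coupled with 3 under CuSO4·5H2O, 1,10-phenanthroline and K3PO4 in toluene at 65 °C; the fallback sets out from 3 and returns to the route at 9. Its own hazard is Cadiot–Chodkiewicz coupling at the free terminal alkyne, which is why it is not the first choice.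

**Further compounds**

F1 | step 5 | 6-methoxy-1-tosylindoline | COc1ccc2CCN(S(=O)(=O)c3ccc(C)cc3)c2c1
F2 | step 7 | 3,5,7-tribromo-6-methoxy-1-tosylindoline (racemic) | COc1c(Br)cc2C(Br)CN(S(=O)(=O)c3ccc(C)cc3)c2c1Br
F3 | step 3 | (bromoethynyl)trimethylsilane | C[Si](C)(C)C#CBr
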